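Q, the limiting reagent, reacts with J, charged at twice its amount, to give D and the by-product X, at 1.8 × 10⁻⁴ /M/s. X binds to J as J.X and to the base G as X.G and L.

    Q + J → X + D (k1 = 1.8 × 10⁻⁴ /M/s)
    J + X ⇌ J.X, settled at all times (K2 = 860 /M)
    X + G ⇌ X.G (K3 = 12 /M, k3 = 0.017 /M/s)
    X + G ⇌ L, settled at all times (K4 = 310 /M)

in all of them: Q 0.079 M; J 0.158 M; time 8.0 h
- west: G 0.120 M
- south-east: G 0.0950 M
- north-west: G 0.160 M

* part of the Q that has reacted at the end, west
* part of the Q that has reacted at the end, south-east
* part of the Q that has reacted at the end, north-west
* what raising the concentration of G from its lowest to its highest value here does to the part of the Q that has reacted (changes below 5 percentage points count as none) (it falls / no change / it rises)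

I work with the fraction left. The excess of J over Q, times the rate constant and the time, gives an exponent w of 0.410. The second-order law then gives the excess divided by (J charge times e^w, minus Q charge): 49.7%, the part of the Q still unreacted if nothing holds J back. G does not enter this formula, so I commit to 50.3% reacted in west, the same figure in south-east and north-west, and no change. I expect this to stand high: at the start of south-east, the equilibrium constant times the charge of the partner is 140 for X binding to J against 29 for X binding to G as L, so J.X withholds some J.

The forecast gives 46.5% in west, 46.3% in south-east and 46.8% in north-west, with no change as the trend. Its ground: “G frees only a little J, because the competing J.X binding remains modest at these conversions”.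

The flasks give 46.5%, 46.3% and 46.8%, with no change: the shift is 0.52 percentage points. The forecast held. West keeps 54% of its Q where my fraction left says 49.7%.

In south-east, with the concentrations as charged, the half-life of free X by the forward step to X.G is 0.12 h, far shorter than the 6.8 h half-life of Q in the step that makes X. At the end of south-east, free X stands at 3.33 × 10⁻⁴ M, while J.X, the resting state of X, holds 0.0270 M, more than the 0.00885 M in L, and free J is 60% of its charge.

With 0.27 M of J in the south-east flask, the fraction left reads 29.5%, so I expect 70.5% reacted, again on the high side. That flask gives 66.3%.

The numbers are those of an exercise; the run is a simulation.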